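**Retrosynthetic overview**
- The two isobutyryl groups are removed from the unsubstituted ring carbons (late C-acylation), which leads back to 2,2'-methylenebis(filicinic acid).
- Both six-membered rings are then opened at once, each at the bond between the bridge-bearing ring carbon and the ring C=O carbon lying between that carbon and the ring CH (double Claisen condensation of the Dieckmann type). This gives an acyclic, mirror-symmetric bis(4,4-dimethyl-3,5-dioxo ester).
- That chain comes from glutaryl dichloride and two dianions of methyl 4-methyl-3-oxopentanoate (two-directional γ-acylation). The glutaryl C2–C3–C4 unit becomes the two bridge-bearing ring carbons and the bridging CH2.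
- Enabling feature: a mirror plane runs through the bridging CH2, and in each ring the quaternary C(CH3)2 carbon sits para to the ring C=O that is closed. The ketone beside C(CH3)2 can therefore enolise only toward the bridge-bearing carbon, which lies six atoms from the ester carbon.
- Ring order: no ring exists before step 2; ring A and ring B form in the same operation, and the acyl groups follow in step 3.

Key step: step 2

Remark: the target has no stereocentre. Each enolised trione is written as one tautomer of a rapidly equilibrating set, and polyanions formed in the flask are listed in neutral form unless stated.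

**Step 1**
Reactants: 1 methyl 4-methyl-3-oxopentanoate; 2 glutaryl dichloride (pentanedioyl dichloride)
Product: 4 dimethyl 4,4,10,10-tetramethyl-3,5,9,11-tetraoxotridecanedioate, via sodium lithium dianion 3 (not isolated)
Conditions: 1 (4.4 equiv), NaH (4.6 equiv), THF, 0 °C; n-BuLi (4.4 equiv), 0 °C; then 2 (1.0 equiv, slow addition), −78 → −30 °C; 1 M HCl
Reagents that add atoms: none
Why: γ-Acylation of a β-keto ester dianion: the more basic C4 carbanion of 3 should attack each acid chloride function of 2 in preference to the C2 enolate terminus, giving the quaternary 4,4-dimethyl-3,5-dioxo ester at both ends in one two-directional operation (amine-free dianion, so no amide formation); no stereocentre is formed.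

**Step 2**
Reactants: 4 dimethyl 4,4,10,10-tetramethyl-3,5,9,11-tetraoxotridecanedioate
Product: 6 2,2'-methylenebis(3,5-dihydroxy-4,4-dimethylcyclohexa-2,5-dien-1-one), via monocyclic keto ester 5 (not isolated)
Conditions: KOtBu (6 equiv), THF/t-BuOH (4:1), 0 → 50 °C; then 1 M HCl, 0 °C
Reagents that add atoms: none
Why: KOtBu first converts both β-keto ester termini into their enolates and then reversibly enolises the C5 and C9 ketones toward C6 and C8, the only direction open because C4 and C10 are quaternary; each ketone enolate attacks through carbon the ester carbonyl six atoms away (C6→C1, C8→C13), methoxide leaves, and the new 1,3,5-trione is at once ionised to a vinylogous carboxylate, which makes each closure irreversible (double Claisen condensation of the Dieckmann type). The closest known reaction type is the Dieckmann-type closure of a δ-keto ester whose ester carries an acidic α-CH, as in the classical keto-malonate route to dimedone, together with the Claisen cyclisation of polyketo esters to acylphloroglucinols. Ring A and ring B each close in the favoured 6-(enolendo)-exo-trig mode, independently at the two ends of the chain. No stereocentre is created. The step needs C- over O-acylation and Claisen over aldol or retro-Claisen chemistry: an O-acylated enol lactone should be reopened by alkoxide and drain to the doubly ionised trione; every other carbon–carbon closure is four- or eight-membered except one reversible six-ring aldol onto a carbonyl masked as its β-keto ester enolate; and that same enolate should protect the 2,2-dimethyl-1,3-diketone from alkoxide cleavage, because fragmentation would have to expel a dianion.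

**Step 3**
Reactants: 6 2,2'-methylenebis(3,5-dihydroxy-4,4-dimethylcyclohexa-2,5-dien-1-one); 7 isobutyryl chloride (2-methylpropanoyl chloride)
Product: 9 2,2'-methylenebis[3,5-dihydroxy-4,4-dimethyl-6-(2-methylpropanoyl)cyclohexa-2,5-dien-1-one] (target), via bis(enol isobutyrate) 8 (not isolated)
Conditions: 7 (2.2 equiv), Et3N (5 equiv), CH2Cl2, 0 °C; then DMAP (0.3 equiv), 0 °C → rt; 1 M HCl
Reagents that add atoms: none
Why: O-acylation of the vinylogous acid followed by DMAP-mediated 1,3 O→C acyl migration (Fries-type rearrangement of an enol ester) should deliver each isobutyryl group to the only unsubstituted ring carbon, because the triketone formed there is removed from the equilibrium as its triethylammonium enolate, whereas acylation at the bridge-bearing carbon would give a non-enolisable, reversibly formed product; no stereocentre is formed.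

**Compound list**
1 | methyl 4-methyl-3-oxopentanoate | COC(=O)CC(=O)C(C)C | starting material
2 | glutaryl dichloride (pentanedioyl dichloride) | O=C(Cl)CCCC(=O)Cl | starting material
3 | sodium lithium dianion of 1 (carbanionic at C2 and C4) | COC(=O)[CH-]C(=O)[C-](C)C.[Na+].[Li+] | intermediate
4 | dimethyl 4,4,10,10-tetramethyl-3,5,9,11-tetraoxotridecanedioate | COC(=O)CC(=O)C(C)(C)C(=O)CCCC(=O)C(C)(C)C(=O)CC(=O)OC | intermediate
5 | methyl 7-(2,4-dihydroxy-3,3-dimethyl-6-oxocyclohexa-1,4-dien-1-yl)-4,4-dimethyl-3,5-dioxoheptanoate (present as its potassium polyenolate) | COC(=O)CC(=O)C(C)(C)C(=O)CCC1=C(O)C(C)(C)C(O)=CC1=O | intermediate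
6 | 2,2'-methylenebis(3,5-dihydroxy-4,4-dimethylcyclohexa-2,5-dien-1-one) (methylenebis-filicinic acid) | CC1(C)C(O)=CC(=O)C(CC2=C(O)C(C)(C)C(O)=CC2=O)=C1O | intermediate
7 | isobutyryl chloride (2-methylpropanoyl chloride) | CC(C)C(=O)Cl | starting material
8 | bis(O-isobutyryl) enol ester of 6, drawn with each ring acylated on the oxygen of the ring carbon between the ring CH and the bridge-bearing carbon (any O-acyl regioisomer should converge on 9) | CC(C)C(=O)OC1=CC(=O)C(C)(C)C(O)=C1CC1=C(O)C(C)(C)C(=O)C=C1OC(=O)C(C)C | intermediate
9 | 2,2'-methylenebis[3,5-dihydroxy-4,4-dimethyl-6-(2-methylpropanoyl)cyclohexa-2,5-dien-1-one] | CC(C)C(=O)C1=C(O)C(C)(C)C(O)=C(CC2=C(O)C(C)(C)C(O)=C(C(=O)C(C)C)C2=O)C1=O | target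

**Step count and risks**
Total step count: 3. Longest linear sequence: 3 steps (from 1 and 2).

Steps most likely to fail, riskiest first:

1. Step 2 (key step). The Claisen closure may stall because the ester sits next to an enolate, leaving time for O-acylation to an enol lactone or slow alkoxide cleavage of the 2,2-dimethyl-1,3-diketone. The fallback sets out from 4 and removes the acidic α-CH of the ester before ring closure. Treatment of 4 with HC(OMe)3 and catalytic H2SO4 in MeOH at rt should convert each β-keto ester into its thermodynamically preferred (E)-β-methoxy enoate, dimethyl (2E,11E)-3,11-dimethoxy-4,4,10,10-tetramethyl-5,9-dioxotrideca-2,11-dienedioate F1. In F1 the ester is neutral and lies cis to the quaternary carbon. LDA (4.4 equiv, THF, −78 → 0 °C) should then form only the C6 and C8 ketone enolates and close both rings by Claisen condensation onto the enoate esters, giving the bis(methyl enol ether) 2,2'-methylenebis(3-hydroxy-5-methoxy-4,4-dimethylcyclohexa-2,5-dien-1-one) F2. Hydrolysis of the vinylogous esters (2 M HCl, THF, 50 °C) returns to the route at 6.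

2. Step 1. Proton transfer from the first-formed δ-keto acid chloride to the strongly basic dianion, followed by O-acylative closure to a six-membered enol lactone, or O- instead of C-acylation at the hindered tertiary carbanion, may erode the double acylation. The fallback sets out from 1 and uses a neutral, base-free acylation. TMSCl and Et3N (pentane, rt) should give the silyl enol ether methyl (Z)-4-methyl-3-(trimethylsilyloxy)pent-2-enoate F3. LDA then TMSCl (THF, −78 °C) should give the bis-silyl dienol ether (1Z)-1-methoxy-4-methyl-1,3-bis(trimethylsilyloxy)penta-1,3-diene F4 (geometry of no consequence). Mukaiyama-type γ-acylation of F4 (2.2 equiv) with 2 (CH2Cl2, −78 → 20 °C, then dilute HCl) returns to the route at 4.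

3. Step 3. Acyl transfer may stop at oxygen or spread over several enol oxygens, and base-induced retro-Michael exchange of the methylene bridge may occur before the free ring carbon is capped. The fallback sets out from 6 and replaces base-mediated O→C transfer by direct, chelation-driven electrophilic C-acylation. Isobutyric anhydride with BF3·OEt2 (0 → 25 °C, kept cold to avoid cyclodehydration) should acylate the free ring carbon of each ring and hold the product as the bis(difluoroboron) chelate of 9 F5. Warming F5 in aqueous MeOH (60 °C) should release the triketone and return to the route at 9.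

**Further compounds**
F1 | step 2 | dimethyl (2E,11E)-3,11-dimethoxy-4,4,10,10-tetramethyl-5,9-dioxotrideca-2,11-dienedioate | COC(=O)/C=C(/OC)C(C)(C)C(=O)CCCC(=O)C(C)(C)/C(OC)=C\C(=O)OC
F2 | step 2 | 2,2'-methylenebis(3-hydroxy-5-methoxy-4,4-dimethylcyclohexa-2,5-dien-1-one) | COC1=CC(=O)C(CC2=C(O)C(C)(C)C(OC)=CC2=O)=C(O)C1(C)C
F3 | step 1 | methyl (Z)-4-methyl-3-(trimethylsilyloxy)pent-2-enoate | COC(=O)/C=C(\O[Si](C)(C)C)C(C)C
F4 | step 1 | (1Z)-1-methoxy-4-methyl-1,3-bis(trimethylsilyloxy)penta-1,3-diene | CO/C(O[Si](C)(C)C)=C/C(O[Si](C)(C)C)=C(C)C
F5 | step 3 | bis(difluoroboron) chelate of 9 (each boron bridging the acyl oxygen and the enol oxygen next to the quaternary carbon) | CC(C)C1=[O+][B-](F)(F)OC2=C1C(=O)C(CC3=C(O)C(C)(C)C4=C(C3=O)C(C(C)C)=[O+][B-](F)(F)O4)=C(O)C2(C)C
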